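At early times the ash flask holds its acidic substrate in several forms: at 0.833 min it has 34.7% acidic substrate and 18.2% target. In ash, the balance of the acidic substrate, the limiting reagent, puts the remaining 47.1% in anion and side product.

| flask | acidic substrate | free base | electrophile | temperature | remark | time |
|---|---|---|---|---|---|---|
| ash | 0.050 M | 0.090 M | 0.055 M | 70 °C | run made earlier |  |
| grey | 0.050 M | 0.0600 M | 0.0550 M | 70 °C |  | 50 min |
| red | 0.050 M | 0.0600 M | 0.0550 M | 45 °C |  | 50 min |

ash run (percent of the acidic substrate charged)

| time / min | target / % | acidic substrate / % |
|---|---|---|
| 0.833 | 18.2 | 34.7 |
| 1.50 | 29.7 | 30.5 |
| 2.50 | 41.2 | 27.0 |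
| 3.00 | 45.2 | 26.0 |
| 4.00 | 51.7 | 22.3 |
| 5.00 | 56.6 | 20.0 |

(readings scatter by 0.5 percentage points)

- candidate steps: acidic substrate + free base <-> protonated base + anion; electrophile + anion -> target; anion -> side product
- the earlier runs do not show what temperature does; that part of a forecast is a guess
- no earlier run changes the charge of free base; that part of a forecast is a guess

- which flask leads in amount of target, in percent of the acidic substrate charged ("all alike" within 1.5 percentage points) (grey / red / all alike)
- how much target is there at the end, in percent of the acidic substrate charged: grey
- how much target is there at the end, in percent of the acidic substrate charged: red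

Each target takes one electrophile and one acidic substrate. We therefore carry the charge ratio, electrophile charged over acidic substrate charged, 110% in grey and red. Target, in percent of the acidic substrate charged, is this ratio times the fraction of electrophile used. With the ratio above one, the ceiling in grey and red is the whole charge of acidic substrate, and reaching it would leave 9.09% of the electrophile.

Now the settings, by our own hand. Lowering the free base from 0.090 M to 0.0600 M leaves 0.0100 M over the acidic substrate instead of 0.0400 M, so we guess that less anion stands at a given moment and target comes later. Raising the time to 50 min, ten times the last ash reading, gives room, since the ash readings of target still rose by 4.9 percentage points in the last 1.00 min. We expect grey to end between the last ash reading of 56.6% and the ceiling. Cooling red to 45 °C is a guess too: it may lag in time, yet a slowed side step could repay that.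

The forecast names grey as leader, with 82% (73% to 90%) for grey and 60% (40% to 74%) for red, reasoning that for red “Fifty minutes then equals about 8 min” at 70 °C.

The flasks come out all alike, with 82.6% target in grey and 82.3% in red, 22 points above the forecast for red.

    acidic substrate + free base ⇌ protonated base + anion, settled at all times (K = 0.730, ΔH = −50.0 kJ mol⁻¹)
    electrophile + anion → target (k = 9.00 M⁻¹ min⁻¹, Ea = 43.0 kJ mol⁻¹)
    anion → side product (k = 0.0350 min⁻¹, Ea = 103 kJ mol⁻¹)
    (constants at 70 °C)

Grey has 25% of its electrophile left at 50.0 min, and the ratio turns that into 82.5% target. In grey, anion goes to target 14 times as fast as to side product just after the start but 3.5 times as fast at 50.0 min, and side product stands at 10.8%. Red at that time has 2.06% side product and 7.35% anion. A neighbour of grey charged with 0.014 M of electrophile has a ratio of 28.0% and gives 27.7% target, with 0.99% of its electrophile left.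

The runs come from a simulation with made-up constants; scatter was added.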